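If a target curve lies flat from its first reading on, its mean can stand for it from there on, so in the alpha run I replaced the curve from 0.500 h on by 24.9% of the substrate charged. Counting one first nucleophile per target, I divided by the 1.3 equiv charged and got 19.2%, which I called the capture share, the part of the charged first nucleophile that ended in target.

- alpha: substrate 0.031 M; first nucleophile 1.3 equiv; second nucleophile 2.5 equiv; capture agent 0.62 mM; the very flask that is asked about, followed so far
- flask: substrate 0.031 M; first nucleophile 1.30 equiv; second nucleophile 2.50 equiv; capture agent 0.620 mM; time 12 h

- alpha (time / h: other capture product / %, target / %): 0.500: 56.8, 25.0; 0.667: 65.1, 25.7; 1.00: 72.2, 24.8; 1.50: 74.7, 24.5; 2.50: 74.9, 25.2; 4.00: 75.2, 24.2; 6.00: 74.0, 24.9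

(standard deviation of a reading: 0.5 percentage points)

1. ratio of other capture product to target at 2.0 min
2. ratio of other capture product to target at 40 min
3. ratio of other capture product to target at 12 h

The readings at 2.50 h summed to 100%, so I let the other capture product take what target left. The capture share then gave a late ratio of 3.02, and I committed to it for 12 h, as the readings showed no drift up to 6.00 h.

One number was not enough earlier. At 40 min the other capture product read 65.1%, so the ratio was 2.61, lower than the late one. At 0.500 h the ratio read 2.28, lower again. The time 2.0 min lies before the first reading, so I expected the ratio there to stand under that and put no figure on it.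

The forecast gave 0.25, 2.6 and 3, calling the early figure “a very uncertain extrapolation”. The flask gave 0.525, 2.60 and 2.99.

    substrate → open intermediate (k = 0.0632 min⁻¹)
    first nucleophile + open intermediate → target (k = 37.8 M⁻¹ min⁻¹)
    second nucleophile + open intermediate → other capture product (k = 8.49 M⁻¹ min⁻¹)
    open intermediate + capture agent → trapped intermediate (k = 0.781 M⁻¹ min⁻¹)
    first nucleophile → decomposed reagent (k = 0.162 min⁻¹)
    2 second nucleophile → homo dimer (k = 0.0679 M⁻¹ min⁻¹)

In this flask, decomposition of first nucleophile had half its turnover behind it by 0.0562 h, sooner than the 0.18 h half-life of substrate by its passing into open intermediate alone. After 1.20 h in this flask, [first nucleophile] stood at 0% of its charge with 1.06% of the substrate still there, so first nucleophile was the limiting reagent of the target channel.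

In the neighbour flask with 0.520 equiv of first nucleophile, other charges as in the recipe, the capture share gave 9.96% target and a ratio of 9.04. The computed neighbour gave 12.9% and 6.76 after 12.0 h, a capture share of 24.8%, higher than the one read from the alpha run.

The earlier runs and the new flask are simulated with constants of no real substance.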